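## Analysis of the target

The target 23 is a germacranolide: a ten-membered carbocycle (C1 to C10; germacrane locants are used for atoms throughout) that shares its C6–C7 bond with an α-methylene-γ-butyrolactone (O–C6, C7, C11=C13H2, C12=O). The carbocycle holds an E-disubstituted alkene C1=C2 and a Z-trisubstituted alkene C4=C5 (methyl C15), with the doubly allylic carbinol C3 between them, a tertiary allylic carbinol C10 (methyl C14) and a (Z)-2-methylbut-2-enoate (angelate) on O8. There are five stereocentres, 3S, 6S, 7R, 8S and 10S. The lactone is cis-fused (H6 and H7 on the same face) and the C8 oxygen is trans to the C7–C11 bond; C3 and C10 are too far from this triad to be set by relay through a flexible ring. The sensitive groups are the C3 carbinol (ionisation, oxidation to a cross-conjugated dienone), the tertiary allylic C10–OH, the α-methylene lactone (Michael acceptor, and able to migrate to O8 once C8–OH is free) and the angelate (isomerises to the tiglate). The hard part is the ten-membered ring itself together with the contiguous triad C6–C7–C8 on it. The feature that invites the key step is the ring-fusion bond C6–C7: it joins an oxygen-bearing carbon (C6) to the γ-carbon of a 2-carbonyl-allyl unit (C7–C11(C12)=C13). An allyl metal at C13 that attacks a C6 aldehyde through C7 therefore makes this bond, the exocyclic C11=C13, the carbocycle and, after acyl transfer, the lactone, and the cis fusion is the syn outcome such allyl metals give by themselves. A second feature: C2=C1–C10(C14)(OH)–C9–C8–C7 is the carbon chain of linalool without its isopropylidene end, so C10 can come from the chiral pool.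

## Retrosynthetic reasoning

**23 ⇒ 22 ⇒ 19 + 20.** The last operations are the release of C3–OH and the esterification of C8–OH with 20. A silyl ether on O3 kept to the end tells the two secondary alcohols apart; the tertiary C10–OH needs no protection during acylation. The angelate goes on late because it would not survive the reducing and organometallic steps.

**19 ⇒ 18.** The C8 oxygen is carried as an aminoxy (N–O) ether, the group in which it is first introduced. Reductive N–O cleavage in aqueous acid is planned to take off the tertiary silyl ether on O10 in the same operation.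

**18 ⇒ 15 (key disconnection).** The C6–C7 bond and the O–C12 bond are cut. C6–C7 is the only bond common to both rings, so cutting it opens the carbocycle and the lactone at once and removes two stereocentres. What is left is the open chain 15, whose three stereocentres (C3, C8, C10) are far apart and can each be set independently. The forward reaction is an intramolecular chromium-mediated allylation of the C6 aldehyde by the C13 allyl bromide, followed by lactonisation. It must close the ten-membered ring, give the syn adduct and choose the face of C7 under the control of C8.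

**15 ⇒ 14 ⇒ 8 + 13.** The E-alkene C1=C2 is the only disubstituted alkene and is cut by cross-metathesis, which tolerates the allylic bromide, the acrylate and a free allylic alcohol. The Z-enal is made only afterwards, from the allylic alcohol 14, because it is the most isomerisation-prone group of the chain.

**8 ⇒ 7 ⇒ 4 + 5, and 4 ⇒ 3 ⇒ 2 ⇒ 1.** The (Z)-2-(bromomethyl)enoate comes from the allylic alcohol 7 by bromination with allylic transposition. 7 comes from the α-oxygenated aldehyde 4 and the acrylate α-anion equivalent made from 5. The C8 oxygen is set by a catalyst-controlled α-oxyamination of aldehyde 3. 3 is the ozonolysis product of the silyl ether 2 of (S)-linalool 1, which supplies C10 and the vinyl group C1=C2.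

**13 ⇒ 12 ⇒ 11 ⇒ 10 ⇒ 9 + 5.** The Z-trisubstituted alkene C4=C5 comes from syn-carbocupration of the ynoate 11 with a methylcopper reagent. The C3 carbinol comes from a catalytic asymmetric alkynylation of enal 9 with 5. Compound 5 is thus used twice, as C11–C13 and as C4–C6.

## Alternatives that were turned down

Alternative 1: (the textbook one) Ring-closing metathesis at C1=C2. The lactone would be made first by an intermolecular Barbier reaction and lactonisation, and the key step would be the closure of the diene lactone A1 with a ruthenium carbene catalyst. It was turned down because the key step would form one C=C bond and no stereocentre. A ten-membered ring with an E-alkene between a quaternary carbinol and a branched allylic carbon is also a poor metathesis product: the less strained Z-isomer or dimers are the likely outcome. The C6/C7 pair would have to be set beforehand under open-chain control.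

Alternative 2: Anionic acetylenic oxy-Cope ring expansion. The C3–C4 bond is cut and a C1–C6 bond is drawn, which leads back to the six-membered ring of the cyclohexanol A2 (C6, C7, C8, C9, C10, C1). Its potassium alkoxide would rearrange by a [3,3] shift to the cyclodeca-2,5-dienone A3. This maps well on the C1=C2/C3/C4=C5 unit: the E-alkene comes from the chair transition state, C3 from chirality transfer out of C1 through an E-enol ether, and the Z-enone from protonation of the allenolate. It was turned down for three reasons. The three lactone carbons cannot be on C7 as an alkenyl group during the rearrangement, because C4≡C5–C6–C7–C11=C13 is a second, less hindered 1,5-enyne that would break C6–C7 instead of C6–C1. The lactone would therefore have to be annulated on the ten-membered ketone (alkylation at C7, reduction at C6, methylenation) under macrocyclic control. And A2 itself, with four stereocentres, an E-enol ether and a syn-diaxial diol, would cost more steps than the whole route below.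

Alternative 3: [2,3]-Wittig ring contraction. The C6–C7 bond is cut and an O–C13 bond is drawn, giving the 13-membered diallyl ether A4. Deprotonation at C6 would contract the ring to the ten-membered homoallylic alcohol A5 with the C6 hydroxyl and the C11=C13 methylene in place. It was turned down because the base has a choice of three activated positions. The doubly allylic, oxygen-bearing C3–H is the most acidic, and C13–H2 is equivalent in kind to C6–H2. The C6/C7 configuration would depend on the folding of a flexible 13-membered ring, and C12 would still have to be oxidised to the lactone carbonyl afterwards.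

Key step: step 12

Remark: atom locants C1 to C15 are germacrane locants, compound names use their own systematic numbering. (S)-Linalool and both enantiomers of the imidazolidinone catalyst and of the ProPhenol ligand are taken as commercial. OTMP = (2,2,6,6-tetramethylpiperidin-1-yl)oxy, TES = triethylsilyl, TBDPS = tert-butyldiphenylsilyl.

## Steps

Step 1
Reactants: 1 (3S)-3,7-dimethylocta-1,6-dien-3-ol ((S)-linalool)
Product: 2 triethyl{[(3S)-3,7-dimethylocta-1,6-dien-3-yl]oxy}silane
Conditions: TESOTf, 2,6-lutidine, CH2Cl2, −78 to 0 °C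
Reagents that add atoms: triethylsilyl trifluoromethanesulfonate, CC[Si](CC)(CC)OS(=O)(=O)C(F)(F)F
Why: Silylation of a hindered tertiary alcohol with a silyl triflate and a hindered pyridine base is standard; the ether keeps the later γ-oxygenated aldehyde from closing to a lactol. The C10 stereocentre (S) comes from the chiral pool and is not touched.

Step 2
Reactants: 2 triethyl{[(3S)-3,7-dimethylocta-1,6-dien-3-yl]oxy}silane
Product: 3 (4S)-4-methyl-4-[(triethylsilyl)oxy]hex-5-enal
Conditions: O3, CH2Cl2, −78 °C, Sudan red end-point; then Me2S, −78 °C to rt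
Reagents that add atoms: ozone, [O-][O+]=O
Why: Ozonolysis with reductive work-up; ozone attacks the electron-rich trisubstituted alkene much faster than the vinyl group on the quaternary carbon, and the dye end-point stops the reaction there.

Step 3
Reactants: 3 (4S)-4-methyl-4-[(triethylsilyl)oxy]hex-5-enal
Product: 4 (2S,4S)-4-methyl-2-[(2,2,6,6-tetramethylpiperidin-1-yl)oxy]-4-[(triethylsilyl)oxy]hex-5-enal
Conditions: TEMPO (1.5 equiv), CuCl2·2H2O (10 mol %), 5-benzyl-2-tert-butyl-3-methylimidazolidin-4-one·TFA (20 mol %, enantiomer chosen for 2S), acetone, air, 0 °C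
Reagents that add atoms: TEMPO (2,2,6,6-tetramethylpiperidin-1-oxyl), CC1(C)CCCC(C)(C)N1[O]
Why: Organocatalytic α-oxyamination of an aldehyde: the enamine is oxidised with copper assistance and trapped by the nitroxyl radical, giving an isolable α-aminoxy aldehyde. The benzyl group of the catalyst shields one face of the E-enamine, so C8 is set by the catalyst and the remote C10 centre should have little say.

Step 4
Reactants: 4 (2S,4S)-4-methyl-2-[(2,2,6,6-tetramethylpiperidin-1-yl)oxy]-4-[(triethylsilyl)oxy]hex-5-enal; 5 methyl prop-2-ynoate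
Product: 7 methyl (4S,6S)-3-hydroxy-6-methyl-2-methylidene-4-[(2,2,6,6-tetramethylpiperidin-1-yl)oxy]-6-[(triethylsilyl)oxy]oct-7-enoate (both C3 epimers), via vinylalane 6 (not isolated)
Conditions: 5, iBu2AlH, N-methylmorpholine N-oxide, THF, 0 °C; then 4, 0 °C to rt; aq. potassium sodium tartrate
Reagents that add atoms: none
Why: 1,4-Hydroalumination of 5 gives the α-aluminated acrylate 6, which adds to the aldehyde (the aluminium variant of the Morita–Baylis–Hillman reaction) without amine base, so the α-stereocentre of 4 should not epimerise. The new carbinol centre forms as a mixture and disappears in step 5.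

Step 5
Reactants: 7 methyl (4S,6S)-3-hydroxy-6-methyl-2-methylidene-4-[(2,2,6,6-tetramethylpiperidin-1-yl)oxy]-6-[(triethylsilyl)oxy]oct-7-enoate
Product: 8 methyl (2Z,4S,6S)-2-(bromomethyl)-6-methyl-4-[(2,2,6,6-tetramethylpiperidin-1-yl)oxy]-6-[(triethylsilyl)oxy]octa-2,7-dienoate
Conditions: NBS, Me2S, CH2Cl2, −20 to 0 °C
Reagents that add atoms: N-bromosuccinimide, O=C1CCC(=O)N1Br
Why: Corey–Kim-type activation gives an alkoxysulfonium salt that bromide displaces in the SN2′ sense; the (Z)-2-(bromomethyl)alk-2-enoate, with the chain trans to the ester, is the usual product. The tertiary silyl ether and the aminoxy group should be inert.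

Step 6
Reactants: 9 (2E)-but-2-enal; 5 methyl prop-2-ynoate
Product: 10 methyl (4S,5E)-4-hydroxyhept-5-en-2-ynoate
Conditions: Me2Zn (3 equiv), (R,R)-ProPhenol or its enantiomer (10 mol %, chosen for 4S), Ph3PO (20 mol %), toluene, 0 °C
Reagents that add atoms: none
Why: Catalytic asymmetric alkynylation: the dinuclear zinc–ProPhenol complex delivers the zinc acetylide of 5 to one face of the enal and sets C3. Alkynylzinc species add 1,2 to enals.

Step 7
Reactants: 10 methyl (4S,5E)-4-hydroxyhept-5-en-2-ynoate
Product: 11 methyl (4S,5E)-4-[(tert-butyldiphenylsilyl)oxy]hept-5-en-2-ynoate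
Conditions: TBDPSCl, imidazole, DMF, 0 °C to rt
Reagents that add atoms: tert-butyl(chloro)diphenylsilane, CC(C)(C)[Si](Cl)(c1ccccc1)c1ccccc1
Why: Standard silylation of a secondary alcohol. TBDPS is chosen because it should survive the aqueous acetic acid of step 13 and still leave with fluoride at the end.

Step 8
Reactants: 11 methyl (4S,5E)-4-[(tert-butyldiphenylsilyl)oxy]hept-5-en-2-ynoate
Product: 12 methyl (2Z,4S,5E)-4-[(tert-butyldiphenylsilyl)oxy]-3-methylhepta-2,5-dienoate
Conditions: Me2CuLi (from MeLi and CuI), THF, −78 °C; MeOH, then aq. NH4Cl at −78 °C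
Reagents that add atoms: lithium dimethylcuprate, [Li+].C[Cu-]C (made in the flask from methyllithium, [Li]C, and CuI)
Why: syn-Carbocupration of the ynoate followed by protonation of the alkenylcuprate with retention at low temperature puts the new methyl cis to the α-hydrogen, so that C3 is cis to the ester carbon: this is the Z geometry of C4=C5. The silyl ether blocks lactonisation to a butenolide.

Step 9
Reactants: 12 methyl (2Z,4S,5E)-4-[(tert-butyldiphenylsilyl)oxy]-3-methylhepta-2,5-dienoate
Product: 13 (2Z,4S,5E)-4-[(tert-butyldiphenylsilyl)oxy]-3-methylhepta-2,5-dien-1-ol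
Conditions: iBu2AlH (2.5 equiv), CH2Cl2, −78 °C; aq. potassium sodium tartrate
Reagents that add atoms: none
Why: 1,2-Reduction of the enoate to the allylic alcohol at low temperature should leave both alkene geometries and the silyl ether untouched.

Step 10
Reactants: 8 methyl (2Z,4S,6S)-2-(bromomethyl)-6-methyl-4-[(2,2,6,6-tetramethylpiperidin-1-yl)oxy]-6-[(triethylsilyl)oxy]octa-2,7-dienoate; 13 (2Z,4S,5E)-4-[(tert-butyldiphenylsilyl)oxy]-3-methylhepta-2,5-dien-1-ol
Product: 14 methyl (2Z,4S,6S,7E,9S,10Z)-2-(bromomethyl)-9-[(tert-butyldiphenylsilyl)oxy]-12-hydroxy-6,10-dimethyl-4-[(2,2,6,6-tetramethylpiperidin-1-yl)oxy]-6-[(triethylsilyl)oxy]dodeca-2,7,10-trienoate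
Conditions: second-generation Hoveyda–Grubbs catalyst (10 mol %), 13 (2.5 equiv), CH2Cl2, 40 °C
Reagents that add atoms: none
Why: Olefin cross-metathesis between the vinyl group of 8 and the propenyl group of 13, with loss of propene. The trisubstituted alkenes of both partners should not react, and a disubstituted alkene between two branched carbons should form as the E-isomer.

Step 11
Reactants: 14 methyl (2Z,4S,6S,7E,9S,10Z)-2-(bromomethyl)-9-[(tert-butyldiphenylsilyl)oxy]-12-hydroxy-6,10-dimethyl-4-[(2,2,6,6-tetramethylpiperidin-1-yl)oxy]-6-[(triethylsilyl)oxy]dodeca-2,7,10-trienoate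
Product: 15 methyl (2Z,4S,6S,7E,9S,10Z)-2-(bromomethyl)-9-[(tert-butyldiphenylsilyl)oxy]-6,10-dimethyl-12-oxo-4-[(2,2,6,6-tetramethylpiperidin-1-yl)oxy]-6-[(triethylsilyl)oxy]dodeca-2,7,10-trienoate
Conditions: MnO2 (excess), CH2Cl2, rt
Reagents that add atoms: none
Why: MnO2 oxidises only the primary allylic alcohol, and the neutral conditions should keep the Z-enal from isomerising. The aldehyde is used at once.

Step 12
Reactants: 15 methyl (2Z,4S,6S,7E,9S,10Z)-2-(bromomethyl)-9-[(tert-butyldiphenylsilyl)oxy]-6,10-dimethyl-12-oxo-4-[(2,2,6,6-tetramethylpiperidin-1-yl)oxy]-6-[(triethylsilyl)oxy]dodeca-2,7,10-trienoate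
Product: 18 (3aS,4S,6S,7E,9S,10Z,11aS)-9-[(tert-butyldiphenylsilyl)oxy]-6,10-dimethyl-3-methylidene-4-[(2,2,6,6-tetramethylpiperidin-1-yl)oxy]-6-[(triethylsilyl)oxy]-3a,4,5,6,9,11a-hexahydrocyclodeca[b]furan-2(3H)-one, via allylchromium dichloride 16 (not isolated), via hydroxy ester 17 (not isolated)
Conditions: CrCl2 (8 equiv), DMF, rt, slow addition of 15 (final 2 mM); aq. NH4Cl; then PPTS (cat.), CH2Cl2, rt
Reagents that add atoms: none
Why: Divalent chromium inserts into the allylic C–Br bond to give the allylchromium 16 (trivalent chromium), which adds through its γ-carbon C7 to the C6 aldehyde in an intramolecular Barbier (Nozaki–Hiyama-type) allylation; the chromium alkoxide, or the hydroxy ester 17 after work-up, then acylates on the methyl ester. The closest known reaction type is the chromium-, zinc- or indium-mediated addition of 2-(bromomethyl)alk-2-enoates to aldehydes to give α-methylene-γ-butyrolactones, which has also been used to close ten-membered germacrane rings. The carbocycle closes in the exo mode at the carbonyl (C6=O stays outside the ring) with allylic transposition, so that C11 and C13 are pushed out of the ring as the exocyclic methylene; the lactone closes by 5-exo-trig attack of O6 on C12. C6 and C7 are formed together in a chair Zimmerman–Traxler transition state in which C8, cis to the CH2Cr group, is axial: this gives the syn adduct and hence the cis-fused lactone. Their absolute sense is set by C8: 1,3-allylic strain turns C8–H into the alkene plane, and the aldehyde should reach C7 anti to the very bulky aminoxy group, on the face where the tether through C9 lies, which corresponds to 6S,7S. The E-alkene C1=C2 and the Z-alkene C4=C5 on either side of C3 hold the chain in a turn and, with slow addition at high dilution, should favour ring closure over intermolecular allylation. The step needs 1,2- rather than 1,4-addition to the enal, which allylchromium reagents give, and it is stereoconvergent with respect to the geometry of the bromide, because 16 equilibrates by 1,3-metal shift before it adds.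

Step 13
Reactants: 18 (3aS,4S,6S,7E,9S,10Z,11aS)-9-[(tert-butyldiphenylsilyl)oxy]-6,10-dimethyl-3-methylidene-4-[(2,2,6,6-tetramethylpiperidin-1-yl)oxy]-6-[(triethylsilyl)oxy]-3a,4,5,6,9,11a-hexahydrocyclodeca[b]furan-2(3H)-one
Product: 19 (3aR,4S,6S,7E,9S,10Z,11aS)-9-[(tert-butyldiphenylsilyl)oxy]-4,6-dihydroxy-6,10-dimethyl-3-methylidene-3a,4,5,6,9,11a-hexahydrocyclodeca[b]furan-2(3H)-one
Conditions: Zn dust, AcOH/THF/H2O (3:1:1), 50 °C
Reagents that add atoms: none
Why: Zinc in aqueous acetic acid reduces the N–O bond of the alkoxyamine to the C8 alcohol, and the same medium hydrolyses the tertiary triethylsilyl ether. The TBDPS ether is stable to this acid and isolated acrylate-type esters are normally not reduced by zinc in acetic acid. The descriptor at C7 (3a) changes from S to R only because the substituent priorities change.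

Step 14
Reactants: 19 (3aR,4S,6S,7E,9S,10Z,11aS)-9-[(tert-butyldiphenylsilyl)oxy]-4,6-dihydroxy-6,10-dimethyl-3-methylidene-3a,4,5,6,9,11a-hexahydrocyclodeca[b]furan-2(3H)-one; 20 (2Z)-2-methylbut-2-enoic acid (angelic acid)
Product: 22 (3aR,4S,6S,7E,9S,10Z,11aS)-9-[(tert-butyldiphenylsilyl)oxy]-6-hydroxy-6,10-dimethyl-3-methylidene-2-oxo-2,3,3a,4,5,6,9,11a-octahydrocyclodeca[b]furan-4-yl (2Z)-2-methylbut-2-enoate, via mixed anhydride 21 (not isolated)
Conditions: 20, 2,4,6-trichlorobenzoyl chloride, Et3N, toluene, rt; then 19, toluene, 80 °C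
Reagents that add atoms: none
Why: Yamaguchi esterification through the mixed anhydride 21, run without a nucleophilic catalyst so that the angelate should not isomerise to the tiglate. Only the secondary C8–OH is acylated; the tertiary C10–OH is too hindered and O3 is still silylated.

Step 15
Reactants: 22 (3aR,4S,6S,7E,9S,10Z,11aS)-9-[(tert-butyldiphenylsilyl)oxy]-6-hydroxy-6,10-dimethyl-3-methylidene-2-oxo-2,3,3a,4,5,6,9,11a-octahydrocyclodeca[b]furan-4-yl (2Z)-2-methylbut-2-enoate
Product: 23 (3aR,4S,6S,7E,9S,10Z,11aS)-6,9-dihydroxy-6,10-dimethyl-3-methylidene-2-oxo-2,3,3a,4,5,6,9,11a-octahydrocyclodeca[b]furan-4-yl (2Z)-2-methylbut-2-enoate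
Conditions: Bu4NF, AcOH (1:1), THF, 0 °C to rt
Reagents that add atoms: none
Why: Fluoride-mediated desilylation; buffering with acetic acid should suppress base-induced isomerisation of the angelate, Michael addition to the methylene lactone and lactone migration. No stereocentre is touched.

## Compound list

1 | (3S)-3,7-dimethylocta-1,6-dien-3-ol ((S)-linalool) | C=C[C@@](C)(O)CCC=C(C)C | starting material
2 | triethyl{[(3S)-3,7-dimethylocta-1,6-dien-3-yl]oxy}silane | C=C[C@@](C)(O[Si](CC)(CC)CC)CCC=C(C)C | intermediate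
3 | (4S)-4-methyl-4-[(triethylsilyl)oxy]hex-5-enal | C=C[C@@](C)(O[Si](CC)(CC)CC)CCC=O | intermediate
4 | (2S,4S)-4-methyl-2-[(2,2,6,6-tetramethylpiperidin-1-yl)oxy]-4-[(triethylsilyl)oxy]hex-5-enal | C=C[C@@](C)(O[Si](CC)(CC)CC)C[C@H](ON1C(C)(C)CCCC1(C)C)C=O | intermediate
5 | methyl prop-2-ynoate (methyl propiolate) | C#CC(=O)OC | starting material
6 | methyl 2-[bis(2-methylpropyl)alumanyl]prop-2-enoate (vinylalane) | C=C(C(=O)OC)[Al](CC(C)C)CC(C)C | intermediate
7 | methyl (4S,6S)-3-hydroxy-6-methyl-2-methylidene-4-[(2,2,6,6-tetramethylpiperidin-1-yl)oxy]-6-[(triethylsilyl)oxy]oct-7-enoate (both C3 epimers) | C=C[C@@](C)(O[Si](CC)(CC)CC)C[C@H](ON1C(C)(C)CCCC1(C)C)C(O)C(=C)C(=O)OC | intermediate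
8 | methyl (2Z,4S,6S)-2-(bromomethyl)-6-methyl-4-[(2,2,6,6-tetramethylpiperidin-1-yl)oxy]-6-[(triethylsilyl)oxy]octa-2,7-dienoate | C=C[C@@](C)(O[Si](CC)(CC)CC)C[C@H](ON1C(C)(C)CCCC1(C)C)/C=C(\CBr)C(=O)OC | intermediate
9 | (2E)-but-2-enal (crotonaldehyde) | C/C=C/C=O | starting material
10 | methyl (4S,5E)-4-hydroxyhept-5-en-2-ynoate | C/C=C/[C@H](O)C#CC(=O)OC | intermediate
11 | methyl (4S,5E)-4-[(tert-butyldiphenylsilyl)oxy]hept-5-en-2-ynoate | C/C=C/[C@H](O[Si](c1ccccc1)(c1ccccc1)C(C)(C)C)C#CC(=O)OC | intermediate
12 | methyl (2Z,4S,5E)-4-[(tert-butyldiphenylsilyl)oxy]-3-methylhepta-2,5-dienoate | C/C=C/[C@H](O[Si](c1ccccc1)(c1ccccc1)C(C)(C)C)/C(C)=C\C(=O)OC | intermediate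
13 | (2Z,4S,5E)-4-[(tert-butyldiphenylsilyl)oxy]-3-methylhepta-2,5-dien-1-ol | C/C=C/[C@H](O[Si](c1ccccc1)(c1ccccc1)C(C)(C)C)/C(C)=C\CO | intermediate
14 | methyl (2Z,4S,6S,7E,9S,10Z)-2-(bromomethyl)-9-[(tert-butyldiphenylsilyl)oxy]-12-hydroxy-6,10-dimethyl-4-[(2,2,6,6-tetramethylpiperidin-1-yl)oxy]-6-[(triethylsilyl)oxy]dodeca-2,7,10-trienoate | OC/C=C(/C)[C@@H](O[Si](c1ccccc1)(c1ccccc1)C(C)(C)C)/C=C/[C@@](C)(O[Si](CC)(CC)CC)C[C@H](ON1C(C)(C)CCCC1(C)C)/C=C(\CBr)C(=O)OC | intermediate
15 | methyl (2Z,4S,6S,7E,9S,10Z)-2-(bromomethyl)-9-[(tert-butyldiphenylsilyl)oxy]-6,10-dimethyl-12-oxo-4-[(2,2,6,6-tetramethylpiperidin-1-yl)oxy]-6-[(triethylsilyl)oxy]dodeca-2,7,10-trienoate | O=C/C=C(/C)[C@@H](O[Si](c1ccccc1)(c1ccccc1)C(C)(C)C)/C=C/[C@@](C)(O[Si](CC)(CC)CC)C[C@H](ON1C(C)(C)CCCC1(C)C)/C=C(\CBr)C(=O)OC | intermediate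
16 | allylchromium dichloride of 15 (C–CrCl2 in place of C–Br, trivalent chromium) | O=C/C=C(/C)[C@@H](O[Si](c1ccccc1)(c1ccccc1)C(C)(C)C)/C=C/[C@@](C)(O[Si](CC)(CC)CC)C[C@H](ON1C(C)(C)CCCC1(C)C)/C=C(\C[Cr](Cl)Cl)C(=O)OC | intermediate
17 | methyl 2-[(1S,2S,3Z,5S,6E,8S,10S)-5-[(tert-butyldiphenylsilyl)oxy]-2-hydroxy-4,8-dimethyl-10-[(2,2,6,6-tetramethylpiperidin-1-yl)oxy]-8-[(triethylsilyl)oxy]cyclodeca-3,6-dien-1-yl]prop-2-enoate | O[C@H]1/C=C(/C)[C@@H](O[Si](c2ccccc2)(c2ccccc2)C(C)(C)C)/C=C/[C@@](C)(O[Si](CC)(CC)CC)C[C@H](ON2C(C)(C)CCCC2(C)C)[C@H]1C(=C)C(=O)OC | intermediate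
18 | (3aS,4S,6S,7E,9S,10Z,11aS)-9-[(tert-butyldiphenylsilyl)oxy]-6,10-dimethyl-3-methylidene-4-[(2,2,6,6-tetramethylpiperidin-1-yl)oxy]-6-[(triethylsilyl)oxy]-3a,4,5,6,9,11a-hexahydrocyclodeca[b]furan-2(3H)-one | C=C1C(=O)O[C@H]2/C=C(/C)[C@@H](O[Si](c3ccccc3)(c3ccccc3)C(C)(C)C)/C=C/[C@@](C)(O[Si](CC)(CC)CC)C[C@H](ON3C(C)(C)CCCC3(C)C)[C@@H]12 | intermediate
19 | (3aR,4S,6S,7E,9S,10Z,11aS)-9-[(tert-butyldiphenylsilyl)oxy]-4,6-dihydroxy-6,10-dimethyl-3-methylidene-3a,4,5,6,9,11a-hexahydrocyclodeca[b]furan-2(3H)-one | C=C1C(=O)O[C@H]2/C=C(/C)[C@@H](O[Si](c3ccccc3)(c3ccccc3)C(C)(C)C)/C=C/[C@@](C)(O)C[C@H](O)[C@@H]12 | intermediate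
20 | (2Z)-2-methylbut-2-enoic acid (angelic acid) | C/C=C(/C)C(=O)O | starting material
21 | (2Z)-2-methylbut-2-enoic 2,4,6-trichlorobenzoic anhydride | C/C=C(/C)C(=O)OC(=O)c1c(Cl)cc(Cl)cc1Cl | intermediate
22 | (3aR,4S,6S,7E,9S,10Z,11aS)-9-[(tert-butyldiphenylsilyl)oxy]-6-hydroxy-6,10-dimethyl-3-methylidene-2-oxo-2,3,3a,4,5,6,9,11a-octahydrocyclodeca[b]furan-4-yl (2Z)-2-methylbut-2-enoate | C=C1C(=O)O[C@H]2/C=C(/C)[C@@H](O[Si](c3ccccc3)(c3ccccc3)C(C)(C)C)/C=C/[C@@](C)(O)C[C@H](OC(=O)/C(C)=C\C)[C@@H]12 | intermediate
23 | (3aR,4S,6S,7E,9S,10Z,11aS)-6,9-dihydroxy-6,10-dimethyl-3-methylidene-2-oxo-2,3,3a,4,5,6,9,11a-octahydrocyclodeca[b]furan-4-yl (2Z)-2-methylbut-2-enoate | C=C1C(=O)O[C@H]2/C=C(/C)[C@@H](O)/C=C/[C@@](C)(O)C[C@H](OC(=O)/C(C)=C\C)[C@@H]12 | target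

## Step count and least certain steps

Total: 15 steps. Longest linear sequence: 11 steps (steps 1 to 5 and 10 to 15, from 1). The branch from 9 has 4 steps (6 to 9) before the union.

**Step 12 (key step).** Most likely failures: attack of the aldehyde on the other face of C7 (syn to the C8 oxygen), which would give the 6,7-diepimeric cis-lactone; intermolecular allylation (oligomers) instead of ring closure; and 1,4-elimination of the aminoxy group from the allylchromium 16. Fallback (sets out from 8 and 13, returns at 18): ring formation and C6–C7 bond formation are separated. 13 is oxidised with MnO2 to (2Z,4S,5E)-4-[(tert-butyldiphenylsilyl)oxy]-3-methylhepta-2,5-dienal F1. F1 is joined with 8 in an intermolecular CrCl2- or zinc-mediated Barbier reaction at normal concentration, and lactonisation gives the open-chain cis-lactone diene F2. Ring-closing metathesis of its propenyl and vinyl groups with the second-generation Hoveyda–Grubbs catalyst then closes C1=C2 and gives 18.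

**Step 10.** The vinyl group of 8 sits on a fully substituted, silylated carbon and is a slow metathesis partner, so self-metathesis of 13 and ring-closing of 8 between its vinyl group and the acrylate alkene (a cyclopentene) may win. Fallback (sets out from 8, returns at 19): the tertiary silyl ether is removed first (PPTS, MeOH) to give methyl (2Z,4S,6S)-2-(bromomethyl)-6-hydroxy-6-methyl-4-[(2,2,6,6-tetramethylpiperidin-1-yl)oxy]octa-2,7-dienoate F3; free tertiary allylic alcohols are better cross-metathesis partners. Cross-metathesis with 13 gives the 6-hydroxy seco alcohol F4, MnO2 gives the enal F5, the chromium-mediated ring closure gives the 6-hydroxy lactone F6, and zinc in aqueous acetic acid gives 19.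

**Step 13.** The N–O cleavage needs warm aqueous acid and zinc. This may reduce or add to the α-methylene lactone, solvolyse the doubly allylic silyl ether or move the lactone to the freed O8. Fallback (sets out from 18, returns at 19): the methylene lactone is masked as its dimethylamine Michael adduct F7 (Me2NH, THF). Zinc in aqueous acetic acid then gives the amino diol F8, and N-methylation (MeI) followed by elimination (NaHCO3) restores the exocyclic alkene and gives 19.

**Step 6.** The small enal 9 may give insufficient enantioselectivity or some conjugate addition. Fallback (sets out from 10 of insufficient enantiomeric purity, returns at 10): 10 is oxidised with MnO2 to methyl (5E)-4-oxohept-5-en-2-ynoate F9, and the alkynyl ketone is reduced by asymmetric transfer hydrogenation with RuCl(p-cymene)[(S,S)-TsDPEN] (or its enantiomer) in iPrOH to 10.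

## Further compounds

F1 | step 12 | (2Z,4S,5E)-4-[(tert-butyldiphenylsilyl)oxy]-3-methylhepta-2,5-dienal | C/C=C/[C@H](O[Si](c1ccccc1)(c1ccccc1)C(C)(C)C)/C(C)=C\C=O
F2 | step 12 | (4S,5S)-5-{(1Z,3S,4E)-3-[(tert-butyldiphenylsilyl)oxy]-2-methylhexa-1,4-dien-1-yl}-3-methylidene-4-{(1S,3S)-3-methyl-1-[(2,2,6,6-tetramethylpiperidin-1-yl)oxy]-3-[(triethylsilyl)oxy]pent-4-en-1-yl}oxolan-2-one (open-chain cis-lactone diene) | C=C1C(=O)O[C@@H](/C=C(/C)[C@@H](O[Si](c2ccccc2)(c2ccccc2)C(C)(C)C)/C=C/C)[C@H]1[C@@H](ON1C(C)(C)CCCC1(C)C)C[C@](C)(O[Si](CC)(CC)CC)C=C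
F3 | step 10 | methyl (2Z,4S,6S)-2-(bromomethyl)-6-hydroxy-6-methyl-4-[(2,2,6,6-tetramethylpiperidin-1-yl)oxy]octa-2,7-dienoate | C=C[C@@](C)(O)C[C@H](ON1C(C)(C)CCCC1(C)C)/C=C(\CBr)C(=O)OC
F4 | step 10 | methyl (2Z,4S,6S,7E,9S,10Z)-2-(bromomethyl)-9-[(tert-butyldiphenylsilyl)oxy]-6,12-dihydroxy-6,10-dimethyl-4-[(2,2,6,6-tetramethylpiperidin-1-yl)oxy]dodeca-2,7,10-trienoate | OC/C=C(/C)[C@@H](O[Si](c1ccccc1)(c1ccccc1)C(C)(C)C)/C=C/[C@@](C)(O)C[C@H](ON1C(C)(C)CCCC1(C)C)/C=C(\CBr)C(=O)OC
F5 | step 10 | methyl (2Z,4S,6S,7E,9S,10Z)-2-(bromomethyl)-9-[(tert-butyldiphenylsilyl)oxy]-6-hydroxy-6,10-dimethyl-12-oxo-4-[(2,2,6,6-tetramethylpiperidin-1-yl)oxy]dodeca-2,7,10-trienoate | O=C/C=C(/C)[C@@H](O[Si](c1ccccc1)(c1ccccc1)C(C)(C)C)/C=C/[C@@](C)(O)C[C@H](ON1C(C)(C)CCCC1(C)C)/C=C(\CBr)C(=O)OC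
F6 | step 10 | (3aS,4S,6S,7E,9S,10Z,11aS)-9-[(tert-butyldiphenylsilyl)oxy]-6-hydroxy-6,10-dimethyl-3-methylidene-4-[(2,2,6,6-tetramethylpiperidin-1-yl)oxy]-3a,4,5,6,9,11a-hexahydrocyclodeca[b]furan-2(3H)-one | C=C1C(=O)O[C@H]2/C=C(/C)[C@@H](O[Si](c3ccccc3)(c3ccccc3)C(C)(C)C)/C=C/[C@@](C)(O)C[C@H](ON3C(C)(C)CCCC3(C)C)[C@@H]12
F7 | step 13 | dimethylamine adduct of 18: 3-[(dimethylamino)methyl] in place of 3-methylidene (configuration at C11 not assigned) | CN(C)CC1C(=O)O[C@H]2/C=C(/C)[C@@H](O[Si](c3ccccc3)(c3ccccc3)C(C)(C)C)/C=C/[C@@](C)(O[Si](CC)(CC)CC)C[C@H](ON3C(C)(C)CCCC3(C)C)[C@@H]12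
F8 | step 13 | dimethylamine adduct of 19: 3-[(dimethylamino)methyl] in place of 3-methylidene (configuration at C11 not assigned) | CN(C)CC1C(=O)O[C@H]2/C=C(/C)[C@@H](O[Si](c3ccccc3)(c3ccccc3)C(C)(C)C)/C=C/[C@@](C)(O)C[C@H](O)[C@@H]12
F9 | step 6 | methyl (5E)-4-oxohept-5-en-2-ynoate | C/C=C/C(=O)C#CC(=O)OC
A1 | alternative 1 | diene lactone for ring-closing metathesis (3,8-bis-TBS, 10-TES, two vinyl groups) | C=C1C(=O)O[C@@H](/C=C(/C)[C@@H](O[Si](C)(C)C(C)(C)C)C=C)[C@H]1[C@@H](O[Si](C)(C)C(C)(C)C)C[C@](C)(O[Si](CC)(CC)CC)C=C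
A2 | alternative 2 | 5-[(tert-butyldimethylsilyl)oxy]-2-{(E)-2-[(4-methoxybenzyl)oxy]ethenyl}-3-methyl-1-(prop-1-yn-1-yl)cyclohexane-1,3-diol (oxy-Cope substrate) | CC#C[C@@]1(O)C[C@@H](O[Si](C)(C)C(C)(C)C)C[C@](C)(O)[C@@H]1/C=C/OCc1ccc(OC)cc1
A3 | alternative 2 | (2Z,5E)-9-[(tert-butyldimethylsilyl)oxy]-7-hydroxy-4-[(4-methoxybenzyl)oxy]-3,7-dimethylcyclodeca-2,5-dien-1-one | O=C1/C=C(/C)[C@@H](OCc2ccc(OC)cc2)/C=C/[C@@](C)(O)C[C@H](O[Si](C)(C)C(C)(C)C)C1
A4 | alternative 3 | 13-membered diallyl ether (O bridging C6 and C13; 3,8-bis-TBS, 10-TES, C12 as PMB ether) | O1C/C=C(/C)[C@@H](O[Si](C)(C)C(C)(C)C)/C=C/[C@@](C)(O[Si](CC)(CC)CC)C[C@H](O[Si](C)(C)C(C)(C)C)/C=C(/COCc2ccc(OC)cc2)C1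
A5 | alternative 3 | ring-contracted ten-membered homoallylic alcohol (C6–OH, C7 bearing 3-[(4-methoxybenzyl)oxy]prop-1-en-2-yl) | O[C@H]1/C=C(/C)[C@@H](O[Si](C)(C)C(C)(C)C)/C=C/[C@@](C)(O[Si](CC)(CC)CC)C[C@H](O[Si](C)(C)C(C)(C)C)[C@H]1C(=C)COCc1ccc(OC)cc1
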